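**Assumptions**
- The target SMILES has no stereocentres, so I treat it as achiral. Any conformational (planar) chirality of the para-phenylene ring is not controlled and is assumed to interconvert.
- Methyl 3-hydroxy-4,5-dimethoxybenzoate (11) is assumed to be commercially available (it comes from methyl gallate).
- I assume an arylacetic acid dianion acylates a methyl benzoate and that the resulting α-aryl β-keto acid decarboxylates on mild acid/heat.

**Retrosynthesis**
- Target **1** comes from trimethyl ether **2** by BBr3 demethylation. **2** comes from macrocyclic stilbene **3** by hydrogenation of the C=C bond.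
- The macrocycle is closed last by ring-closing metathesis of bis-styrene ketone **4**, which forms the B–C bridge.
- **4** is made from vinyl acid **5** and vinyl ester **6** by an Ivanov-type acylation with decarboxylation, which forms the deoxybenzoin C(=O)–CH2 link.
- **5** and **6** each come from SNAr diaryl-ether formation (ortho- or para-CHO activation) followed by Wittig methylenation of the CHO.
- Order of bond formation: the two diaryl ethers, then the ketone, then the macrocycle (RCM), then C=C reduction and demethylation.

---

**Step 1**
Reactants: **7** 3-hydroxyphenylacetic acid; **8** 2-fluoro-3-methoxybenzaldehyde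
Product: **9** 2-[3-(2-formyl-6-methoxyphenoxy)phenyl]acetic acid
Conditions: Cs2CO3 (3 equiv), DMF, 120 °C; then aqueous HCl workup
Reagents that add atoms: none
Why: The ortho-CHO activates the C–F bond for SNAr by the phenoxide, giving the A–B diaryl ether (SNAr etherification). The carboxylate is a spectator and no stereocentre is formed.

**Step 2**
Reactants: **9**; **10** methyltriphenylphosphonium bromide
Product: **5** 2-[3-(2-methoxy-6-vinylphenoxy)phenyl]acetic acid
Conditions: **10** (3 equiv), KOtBu (3.3 equiv), THF, 0 °C → rt; acid/base extraction
Reagents that add atoms: methyltriphenylphosphonium bromide, C[P+](c1ccccc1)(c1ccccc1)c1ccccc1.[Br-] (adds the =CH2 carbon)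
Why: Wittig methylenation converts the aldehyde to a styrene, and the excess base covers the CO2H. The extra equivalent of ylide is there because the carboxylic acid consumes one equivalent of base.

**Step 3**
Reactants: **11** methyl 3-hydroxy-4,5-dimethoxybenzoate; **12** 4-fluorobenzaldehyde
Product: **13** methyl 3-(4-formylphenoxy)-4,5-dimethoxybenzoate
Conditions: K2CO3, DMF, 100 °C
Reagents that add atoms: none
Why: The para-CHO activates the C–F bond, and SNAr with the phenol forms the C–D diaryl ether (SNAr etherification). No stereocentre is formed.

**Step 4**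
Reactants: **13**; **10**
Product: **6** methyl 3,4-dimethoxy-5-(4-vinylphenoxy)benzoate
Conditions: **10** (1.3 equiv), KOtBu (1.4 equiv), THF, 0 °C → rt
Reagents that add atoms: methyltriphenylphosphonium bromide (**10**), SMILES as in Step 2
Why: The non-stabilised ylide reacts with the aldehyde far faster than with the ester (Wittig methylenation), and the ester survives.

**Step 5**
Reactants: **5** vinyl acid; **6** vinyl ester
Product: **4** 1-[3,4-dimethoxy-5-(4-vinylphenoxy)phenyl]-2-[3-(2-methoxy-6-vinylphenoxy)phenyl]ethan-1-one
Conditions: **5** + LDA (2.1 equiv), THF, −78 → 0 °C; add **6** (0.7 equiv), −78 °C → rt; then 2 M HCl, THF, 60 °C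
Reagents that add atoms: none (MeOH and CO2 are lost)
Why: The dianion of the arylacetic acid acylates the aryl ester (Ivanov/Claisen-type acylation). The α-aryl β-keto acid then loses CO2 on acidification and heating, giving the deoxybenzoin. The vinyl groups are untouched and no stereocentre is formed.

**Step 6**
Reactants: **4**
Product: **3** macrocyclic stilbene trimethyl ether (E/Z mixture)
Conditions: Hoveyda–Grubbs II (15 mol %), 1,2-DCE, 2 mM, 80 °C, N2 sparge
Reagents that add atoms: none (ethylene is released)
Why: Ring-closing metathesis of the two styrenes forms the 18-membered macrocycle. The ortho-alkoxy styrene chelates the catalyst, and both E and Z isomers converge in the next step.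

**Step 7**
Reactants: **3**
Product: **2** saturated macrocycle trimethyl ether
Conditions: H2 (1 atm), 10% Pd/C, EtOAc, rt, 2 h
Reagents that add atoms: none (H2 adds only hydrogen)
Why: Heterogeneous hydrogenation reduces the stilbene to the CH2CH2 bridge. Aryl ketone and aryl ethers survive neutral, short-time Pd/C conditions.

**Step 8**
Reactants: **2**
Product: **1** Marchantin G
Conditions: BBr3 (8 equiv), CH2Cl2, −78 °C → rt; then MeOH/H2O quench
Reagents that add atoms: none (the methyl groups leave as MeBr)
Why: BBr3 cleaves the three aryl methyl ethers to give the catechol and phenol. The diaryl ethers and the aryl ketone survive. The alkene was already reduced so that HBr cannot add to it.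

---

**Final checks**
- The three OMe groups are on ring B (b2), ring D (d5) and ring D (d6). Step 8 converts them to the three OH groups of the target.
- Atom balance for the ketone (Step 5): C17H16O4 (**5**) + C18H18O5 (**6**) − CH4O − CO2 = C33H30O6 (**4**). RCM (−C2H4) gives C31H26O6 (**3**). Hydrogenation (+H2) gives C31H28O6 (**2**). Demethylation (−3 CH2) gives C28H22O6, which matches the target formula.
- Ring pattern check: ring A is meta (CH2 / O); ring B has OAr, OH and CH2CH2 on adjacent positions; ring C is para; ring D is 3-acyl-5-aryloxy-1,2-diol-type (gallate pattern). All match the SMILES, and the target has no stereocentres to set.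

---

**Compound list**

| No. | Name | SMILES | Role |
|---|---|---|---|
| 1 | Marchantin G | O=C1Cc2cccc(c2)Oc2c(O)cccc2CCc2ccc(cc2)Oc2cc1cc(O)c2O | target |
| 2 | Saturated macrocycle trimethyl ether | O=C1Cc2cccc(c2)Oc2c(OC)cccc2CCc2ccc(cc2)Oc2cc1cc(OC)c2OC | intermediate |
| 3 | Macrocyclic stilbene trimethyl ether (E/Z unspecified) | O=C1Cc2cccc(c2)Oc2c(OC)cccc2C=Cc2ccc(cc2)Oc2cc1cc(OC)c2OC | intermediate |
| 4 | Bis-styrene deoxybenzoin | C=Cc1ccc(Oc2cc(C(=O)Cc3cccc(Oc4c(OC)cccc4C=C)c3)cc(OC)c2OC)cc1 | intermediate |
| 5 | 2-[3-(2-Methoxy-6-vinylphenoxy)phenyl]acetic acid | OC(=O)Cc1cccc(Oc2c(OC)cccc2C=C)c1 | intermediate |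
| 6 | Methyl 3,4-dimethoxy-5-(4-vinylphenoxy)benzoate | COC(=O)c1cc(Oc2ccc(C=C)cc2)c(OC)c(OC)c1 | intermediate |
| 7 | 3-Hydroxyphenylacetic acid | OC(=O)Cc1cccc(O)c1 | starting material |
| 8 | 2-Fluoro-3-methoxybenzaldehyde | O=Cc1cccc(OC)c1F | starting material |
| 9 | 2-[3-(2-Formyl-6-methoxyphenoxy)phenyl]acetic acid | OC(=O)Cc1cccc(Oc2c(OC)cccc2C=O)c1 | intermediate |
| 10 | Methyltriphenylphosphonium bromide | C[P+](c1ccccc1)(c1ccccc1)c1ccccc1.[Br-] | starting material (reagent) |
| 11 | Methyl 3-hydroxy-4,5-dimethoxybenzoate | COC(=O)c1cc(O)c(OC)c(OC)c1 | starting material |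
| 12 | 4-Fluorobenzaldehyde | O=Cc1ccc(F)cc1 | starting material |
| 13 | Methyl 3-(4-formylphenoxy)-4,5-dimethoxybenzoate | COC(=O)c1cc(Oc2ccc(C=O)cc2)c(OC)c(OC)c1 | intermediate |

**Total steps:** 8
**Longest linear sequence:** 6 steps (7 → 9 → 5 → 4 → 3 → 2 → 1)

**Three steps most likely to fail, with fallbacks**
1. **Step 6 (macro-RCM).** Strain or oligomerisation may dominate. Fallback: change the ring-closing bond. Make the B–C bibenzyl by an intermolecular Wittig/hydrogenation first, then close the ring by intramolecular Cu-mediated (Chan–Lam/Ullmann) A–O–B diaryl-ether formation.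
2. **Step 5 (dianion acylation and decarboxylation).** The electron-rich ester may be unreactive. Fallback: convert **6** to its Weinreb amide and react it with a benzylic Grignard from the A–B fragment (or use a Pd-catalysed α-arylation of the aryl methyl ketone with the aryl bromide of ring A). Either route forms the same ketone.
3. **Step 1 (hindered SNAr next to OMe).** The OMe ortho to the fluorine may make the SNAr too slow. Fallback: use Cu-catalysed Ullmann coupling (CuI, N,N-dimethylglycine, Cs2CO3, dioxane, 90 °C) of the phenol **7** with 2-bromo-3-methoxybenzaldehyde.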